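(The readings are simulated with constants of no real substance; the scatter is artificial.)

A small charge of Wu, 0.700 equiv in beta, might seem likely to leave Ej in the lead at 100 min. Turn the question round: what must be true for that?

in all of them: Ej 0.050 M
- maple: Wu 0.72 equiv; run made earlier
- elm: Wu 1.1 equiv; run made earlier
- cedar: Wu 1.9 equiv; run made earlier
- beta: Wu 0.700 equiv; time 100 min
- zeta: Wu 1.00 equiv; time 100 min
- theta: Wu 1.60 equiv; time 100 min

| run | time / min | Ez / % | Ej.Dw / % | Ej / % | Dw / % | Uj / % |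
|---|---|---|---|---|---|---|
| maple | 6.00 | 0 | 4.0 | 91.9 | 3.8 | 0 |
| maple | 12.0 | 0 | 10.8 | 83.4 | 7.3 | 0.2 |
| maple | 30.0 | 0.9 | 31.0 | 61.9 | 6.9 | 0 |
| maple | 80.0 | 0.7 | 60.0 | 33.5 | 4.4 | 0 |
| elm | 8.00 | 0 | 8.1 | 84.0 | 7.4 | 0 |
| elm | 25.0 | 0.9 | 33.8 | 55.8 | 10.2 | 0 |
| elm | 50.0 | 1.2 | 55.9 | 32.2 | 9.3 | 0.3 |
| elm | 80.0 | 1.6 | 70.7 | 19.2 | 7.7 | 1.4 |
| cedar | 20.0 | 2.0 | 35.7 | 44.4 | 16.8 | 0.2 |
| cedar | 40.0 | 3.4 | 58.7 | 21.5 | 12.8 | 1.4 |
| cedar | 50.0 | 3.3 | 64.6 | 15.9 | 13.1 | 1.2 |
| cedar | 80.0 | 4.7 | 72.9 | 7.7 | 9.3 | 4.7 |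

(readings scatter by 0.5 percentage points)

- which of these there is most of at the end, counted by the Ej in it, beta (Dw / Uj / Ej.Dw / Ej / Ez)
- which of these there is most of at the end, counted by the Ej in it, zeta (Dw / Uj / Ej.Dw / Ej / Ez)
- which of these there is most of at the end, counted by the Ej in it, theta (Dw / Uj / Ej.Dw / Ej / Ez)
- how much there is at the end of the one of these that leads, in percent of the Ej charged: beta
- how much there is at the end of the one of these that leads, in percent of the Ej charged: zeta
- how much there is at the end of the one of these that leads, in percent of the Ej charged: theta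

- in percentages every species weighs as the Ej in it: one Ej.Dw counts as two
- the earlier runs were read with a standard deviation of 0.5 percentage points

For Ej to lead, it must still stand above Ej.Dw at the end. So count turnovers of Ej as halvings. Call equivalents of Wu times minutes the dose. Treat Ej as pseudo-first-order in the charged Wu, with Ej at 0.050 M. Maple's last reading then gives the dose that takes Ej to a half of its charge, the halving dose:

36.5 min at one equiv of Wu

Divide a flask's dose by it and you have its halving count. Elm shows where the lead changes: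

count 0.753: Ej 55.8 %, Ej.Dw 33.8 %

count 1.51: Ej 32.2 %, Ej.Dw 55.9 %

So, on elm's readings, the lead changes between these two counts, and the opposite outcome needs a count below 1.51. My own count for the new flasks, with the Ej it leaves:

beta: 1.92, Ej 26.4 %

zeta: 2.74, Ej 15.0 %

theta: 4.38, Ej 4.80 %

Each count stands above 1.51, so I expect Ej.Dw to lead in each flask. Beta has the lowest count, and it still stands above that mark. The Ej figure for theta is probably low: cedar read 7.7 % where the count gives 5.58 %.

The forecast said “Ej.Dw should lead in all three runs”. It named Ej.Dw, Ej.Dw and Ej.Dw, at 65 %, 74 % and 76 %.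

The flasks give Ej.Dw, Ej.Dw and Ej.Dw, at 65.5 %, 73.8 % and 77.0 %, with Ej at 28.9 %, 17.1 % and 7.45 %.

    Ej + Wu ⇌ Ze + Dw (K = 1.10, k = 0.320 /M/min)
    Dw + Wu ⇌ Ze + Ez (K = 1.90, k = 0.110 /M/min)
    Ez + Wu ⇌ Ze + Uj (K = 63.0, k = 0.290 /M/min)
    Ze + Dw → Ze.Dw (k = 0.0750 /M/min)
    Ej + Dw → Ej.Dw (k = 2.30 /M/min)

Beta ends at 65.5 % of Ej.Dw partly because free Wu shrinks, to 43 % of its charge, and because the time given is short. With Wu held up, beta gives 73.7 %. Left to 1000 min, it gives 93.0 %.

Now read beta at 40 min. The halving dose gives a count of 0.767, close to elm's 0.753, so Ej should lead, with 58.8 % left. The flask shows Ej ahead, 54.8 % against 38.3 % of Ej.Dw.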